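Eudesmane numbering is used throughout (C4 bears the aryloxy group, C10 the angular methyl, C7 the C11 carbinol). Retrosynthetic cuts, in order: C4–OAr (magnolol added to a C4=C15 alkene), C4=C15 (methylenation of a C4 ketone), C3–C4 (ring A, acylation by a C3 organolithium), then C5–C10 of ring B.
The enabling feature is ring B (C5 to C10): C5 (ring-fusion CH) and C10 (quaternary, CH3) are adjacent stereocentres in a cyclohexane that also holds C7. This maps onto a δ-lactone O–C4(=O)–C5–C6–C7–C8 carrying the C9=C10 alkene on C8, whose ketene acetal contracts by a [3,3] shift (C5–C10 made, C8–O broken).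
The lactone is cut at O–C4 (oxidative lactonisation of a 1,5-diol), C11–CH3 (Grignard) and C7–C8 (syn-aldol of a pent-4-enoyl imide with a (Z)-enal made by carbocupration of propyne).
Forward: enal and imide are joined by the aldol, the chain is trimmed to the 7,8-trans lactone, ring B arises in step 10, ring A in step 14, then methylenation, etherification with magnolol and desilylation.
Stereochemistry: C7 and C8 come from the oxazolidinone-controlled aldol; C8 is traded suprafacially for C5 and C10 in the boat transition state, the (Z) alkene fixing C10; C4 comes from α-face capture of the tertiary cation, anti to the axial C10 methyl.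

Key step: step 10

Remark: the C1–C3 arm is carried as a benzyl ether, because a 3-halopropylmagnesium halide would collapse to cyclopropane; the target is taken as the (4R,5R,7R,10R) isomer of the SMILES (trans-decalin, 4α-aryloxy, 7β side chain).

Step 1
Reactants: 1 benzyl 3-bromopropyl ether; 2 propyne
Product: 6 benzyl (Z)-5-iodo-4-methylpent-4-en-1-yl ether, via Grignard reagent 3 (not isolated), via alkylcopper 4 (not isolated), via alkenylcopper 5 (not isolated)
Conditions: Mg, Et2O; CuBr·SMe2, Et2O/Me2S, −45 °C; propyne, −25 °C; I2, −50 → 0 °C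
Reagents that add atoms: iodine, [I][I]
Why: Normant carbocupration: the primary alkylcopper adds syn across propyne with the alkyl group going to the methyl-bearing carbon, so chain and copper end up cis, and iodinolysis with retention gives the (Z)-iodide whose geometry later decides C10.

Step 2
Reactants: 6 benzyl (Z)-5-iodo-4-methylpent-4-en-1-yl ether
Product: 8 (Z)-6-(benzyloxy)-3-methylhex-2-enal, via alkenyllithium 7 (not isolated)
Conditions: t-BuLi (2.1 equiv), Et2O, −78 °C; DMF, −78 → 0 °C; aq. NH4Cl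
Reagents that add atoms: N,N-dimethylformamide, CN(C)C=O
Why: Iodine–lithium exchange proceeds with retention of the alkene geometry and the alkenyllithium is formylated by DMF (Bouveault aldehyde synthesis), giving the (Z)-enal.

Step 3
Reactants: 9 (S)-4-benzyl-1,3-oxazolidin-2-one; 10 pent-4-enoyl chloride
Product: 12 (S)-4-benzyl-3-(pent-4-enoyl)-1,3-oxazolidin-2-one, via N-lithio oxazolidinone 11 (not isolated)
Conditions: n-BuLi, THF, −78 °C; 10, −78 → 0 °C
Reagents that add atoms: none
Why: N-Acylation of the lithiated oxazolidinone with the acid chloride is the standard preparation of the aldol substrate and creates no stereocentre.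

Step 4
Reactants: 12 (S)-4-benzyl-3-(pent-4-enoyl)-1,3-oxazolidin-2-one; 8 (Z)-6-(benzyloxy)-3-methylhex-2-enal
Product: 15 (4S)-4-benzyl-3-[(2S,3R,4Z)-8-(benzyloxy)-3-hydroxy-5-methyl-2-(prop-2-en-1-yl)oct-4-enoyl]-1,3-oxazolidin-2-one, via boron enolate 13 (not isolated), via boron aldolate 14 (not isolated)
Conditions: Bu2BOTf, Et3N, CH2Cl2, −78 → 0 °C; 8, −78 → 0 °C; pH 7 buffer, MeOH, H2O2, 0 °C
Reagents that add atoms: none
Why: Evans syn-aldol reaction: the (Z)-boron enolate adds to the enal through a closed chair transition state on the face away from the benzyl group, which sets C7 (S) and C8 (R) together in the syn relationship that becomes the 7,8-trans lactone.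

Step 5
Reactants: 15 the aldol imide
Product: 16 methyl (2S,3R,4Z)-8-(benzyloxy)-3-hydroxy-5-methyl-2-(prop-2-en-1-yl)oct-4-enoate
Conditions: NaOMe, MeOH/CH2Cl2, −20 → 0 °C
Reagents that add atoms: sodium methoxide (NaOMe), C[O-].[Na+]
Why: Methoxide attacks the exocyclic imide carbonyl (nucleophilic acyl substitution), releasing the auxiliary as its sodium salt without touching C7 or C8 at low temperature.

Step 6
Reactants: 16 the β-hydroxy methyl ester
Product: 17 (3S,4R,5Z)-9-(benzyloxy)-2,6-dimethyl-3-(prop-2-en-1-yl)non-5-ene-2,4-diol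
Conditions: MeMgBr (excess), THF, 0 °C → rt; aq. NH4Cl
Reagents that add atoms: methylmagnesium bromide, C[Mg]Br
Why: Double Grignard addition to the methyl ester, assisted by the neighbouring magnesium alkoxide, builds the C11 dimethylcarbinol and leaves the two stereocentres untouched.

Step 7
Reactants: 17 the 2,4-diol
Product: 19 (3S,4R,5Z)-9-(benzyloxy)-2,6-dimethyl-3-(prop-2-en-1-yl)-2-(triethylsilyloxy)-4-(trimethylsilyloxy)non-5-ene, via mono-TMS ether 18 (not isolated)
Conditions: TMSCl, Et3N, CH2Cl2, −20 °C; then 2,6-lutidine, TESOTf (excess), −78 → 0 °C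
Reagents that add atoms: chlorotrimethylsilane, C[Si](C)(C)Cl; triethylsilyl trifluoromethanesulfonate, CC[Si](CC)(CC)OS(=O)(=O)C(F)(F)F
Why: Chemoselective silylation: TMSCl with Et3N reaches only the secondary allylic hydroxyl, after which the silyl triflate caps the tertiary one, taken in excess because the chloride present turns part of it into unreactive TESCl.

Step 8
Reactants: 19 the TMS/TES bis-silyl ether
Product: 22 (4S,5R,6Z)-10-(benzyloxy)-7-methyl-4-[2-(triethylsilyloxy)propan-2-yl]dec-6-ene-1,5-diol, via alkylborane 20 (not isolated), via TMS-protected alcohol 21 (not isolated)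
Conditions: 9-BBN, THF, 0 °C → rt; NaOH, H2O2, 0 °C; then K2CO3, MeOH, rt
Reagents that add atoms: hydrogen peroxide, OO
Why: Hydroboration–oxidation with the bulky 9-BBN is anti-Markovnikov and selects the monosubstituted alkene over the trisubstituted one, and basic methanolysis then removes the TMS ether but not the tertiary TES ether.

Step 9
Reactants: 22 the 1,5-diol
Product: 23 (5S,6R)-6-[(1Z)-5-(benzyloxy)-2-methylpent-1-en-1-yl]-5-[2-(triethylsilyloxy)propan-2-yl]oxan-2-one (7,8-trans lactone)
Conditions: TEMPO (cat.), PhI(OAc)2, NaHCO3, CH2Cl2, rt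
Reagents that add atoms: none
Why: Oxidative lactonisation: the oxoammonium salt from TEMPO oxidises the primary alcohol, the C8 hydroxyl closes the lactol and a second oxidation gives the δ-lactone, with C7 and C8 unchanged and trans.

Step 10
Reactants: 23 the 7,8-trans lactone
Product: 26 (1R,2R,5S)-2-[3-(benzyloxy)propyl]-2-methyl-5-[2-(triethylsilyloxy)propan-2-yl]cyclohex-3-ene-1-carboxylic acid, via silyl ketene acetal 24 (not isolated), via TMS ester 25 (not isolated)
Conditions: LDA, TMSCl/Et3N, THF, −78 °C → rt; toluene, 105 °C; aq. citric acid, THF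
Reagents that add atoms: none
Why: Deprotonation at C5 in the presence of TMSCl gives the cyclic O-silyl ketene acetal 24 (C5=C4(OSi)–O), whose C9=C10 alkene can reach C5 only by folding across the ring, so the Ireland–Claisen [3,3] shift runs through a boat-shaped, bicyclo[2.2.2]octane-like array (C5, C4, O, C8, C9, C10) in which C5–C10 forms as C8–O breaks; this ring contraction of alkenyl lactones is a known reaction type. Ring B (C5 to C10) closes by this concerted, suprafacial bond formation between the ketene-acetal carbon and the distal alkene carbon, which leaves C8=C9 inside the new cyclohexene and the C4 carboxyl on C5. The C8–O stereocentre is consumed and its chirality is handed to both new centres: at C5 the hydrogen must point outward because the ketene acetal is held in the ring, and at C10 the (Z) alkene places the C1 chain (cis to C8) anti to C4 and the methyl syn to it, which is the later trans ring fusion. C7 is a spectator, and because the lactone is 7,8-trans its silyloxypropyl group lies in the open sector of the boat, on the face that carries C4 and the C10 methyl and away from the C1 chain. The step needs full facial fidelity and O- rather than C-silylation: the six-membered tether allows only the boat and ties the ketene-acetal geometry, the (Z) alkene and the trans substituents fix the faces, and the internal TMSCl/Et3N quench at −78 °C suppresses C-silylation and ketene formation.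

Step 11
Reactants: 26 the cyclohexenecarboxylic acid
Product: 28 (1R,2R,5S)-2-[3-(benzyloxy)propyl]-N-methoxy-N,2-dimethyl-5-[2-(triethylsilyloxy)propan-2-yl]cyclohex-3-ene-1-carboxamide, via acid chloride 27 (not isolated)
Conditions: 1-chloro-N,N,2-trimethylprop-1-en-1-amine, CH2Cl2, 0 °C; MeNHOMe·HCl, pyridine, 0 °C → rt
Reagents that add atoms: N,O-dimethylhydroxylamine hydrochloride, CNOC.Cl
Why: The α-chloroenamine converts the hindered acid into its chloride under neutral conditions that spare the silyl ether, and amidation with N,O-dimethylhydroxylamine gives the Weinreb amide without epimerising C5.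

Step 12
Reactants: 28 the unsaturated Weinreb amide
Product: 29 (1R,2S,5R)-2-(3-hydroxypropyl)-N-methoxy-N,2-dimethyl-5-[2-(triethylsilyloxy)propan-2-yl]cyclohexane-1-carboxamide
Conditions: H2 (3 atm), 10% Pd/C, EtOAc, rt
Reagents that add atoms: none
Why: Heterogeneous catalytic hydrogenation saturates the cis-disubstituted C8=C9 alkene and hydrogenolyses the benzyl ether in the same operation, creating no stereocentre and leaving the amide N–O bond and the silyl ether intact in EtOAc.

Step 13
Reactants: 29 the hydroxypropyl Weinreb amide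
Product: 30 (1R,2S,5R)-2-(3-iodopropyl)-N-methoxy-N,2-dimethyl-5-[2-(triethylsilyloxy)propan-2-yl]cyclohexane-1-carboxamide
Conditions: I2, PPh3, imidazole, CH2Cl2, 0 °C → rt
Reagents that add atoms: iodine, [I][I]
Why: Appel-type iodination: the primary alcohol is activated as its oxyphosphonium salt and displaced by iodide in an SN2 reaction, while the amide and silyl ether are inert.

Step 14
Reactants: 30 the iodopropyl Weinreb amide
Product: 32 (4aR,7R,8aR)-4a-methyl-7-[2-(triethylsilyloxy)propan-2-yl]octahydronaphthalen-1(2H)-one (trans-fused), via alkyllithium 31 (not isolated)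
Conditions: t-BuLi (2.1 equiv), Et2O/pentane, −78 → −20 °C; aq. NH4Cl
Reagents that add atoms: none
Why: Iodine–lithium exchange with t-BuLi is faster than its attack on the hindered amide, and the primary alkyllithium then acylates itself on the Weinreb amide (6-exo-trig nucleophilic acyl substitution through a stable chelate), closing ring A as the trans-fused decalone, which is also the more stable C5 epimer.

Step 15
Reactants: 32 the trans-decalone
Product: 33 triethyl({2-[(2R,4aR,8aS)-4a-methyl-8-methylidenedecahydronaphthalen-2-yl]propan-2-yl}oxy)silane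
Conditions: Ph3PCH3Br, KOtBu, toluene, 90 °C
Reagents that add atoms: methyltriphenylphosphonium bromide, C[P+](c1ccccc1)(c1ccccc1)c1ccccc1.[Br-]
Why: Wittig methylenation turns the hindered C4 ketone into the exocyclic C4=C15 alkene, and enolisation at C5 under the basic conditions can only return the more stable trans ring fusion.

Step 16
Reactants: 33 the exocyclic alkene; 34 magnolol
Product: 35 2'-{[(1R,4aR,7R,8aR)-1,4a-dimethyl-7-[2-(triethylsilyloxy)propan-2-yl]decahydronaphthalen-1-yl]oxy}-5,5'-di(prop-2-en-1-yl)biphenyl-2-ol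
Conditions: 34 (4 equiv), TfOH (10 mol%), CH2Cl2, −78 → −40 °C; Et3N
Reagents that add atoms: none
Why: Brønsted-acid-catalysed Markovnikov hydroaryloxylation, the reaction type that gives aryl tert-butyl ethers from isobutene: protonation at C15 gives the tertiary C4 cation, which a phenol oxygen of the C2-symmetric diol captures kinetically at low temperature from the α face, opposite the axial C10 methyl, to set C4 as R, while the monosubstituted allyl groups are far less readily protonated.

Step 17
Reactants: 35 the silylated aryl ether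
Product: 36 eudesmagnolol, 2'-{[(1R,4aR,7R,8aR)-7-(2-hydroxypropan-2-yl)-1,4a-dimethyldecahydronaphthalen-1-yl]oxy}-5,5'-di(prop-2-en-1-yl)biphenyl-2-ol
Conditions: TBAF, THF, 0 → 40 °C
Reagents that add atoms: none
Why: Fluoride-mediated desilylation cleaves the tertiary TES ether under non-acidic conditions that leave the acid-labile tertiary alkyl aryl ether, the phenol and the allyl groups untouched.

Compound list
1 | benzyl 3-bromopropyl ether | BrCCCOCc1ccccc1 | starting material
2 | propyne | CC#C | starting material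
3 | 3-(benzyloxy)propylmagnesium bromide | Br[Mg]CCCOCc1ccccc1 | intermediate
4 | 3-(benzyloxy)propylcopper (as its MgBr2 complex) | [Cu]CCCOCc1ccccc1 | intermediate
5 | (Z)-[5-(benzyloxy)-2-methylpent-1-en-1-yl]copper (copper cis to the chain) | [Cu]/C=C(/C)CCCOCc1ccccc1 | intermediate
6 | benzyl (Z)-5-iodo-4-methylpent-4-en-1-yl ether (iodine cis to the chain) | [I]/C=C(/C)CCCOCc1ccccc1 | intermediate
7 | (Z)-[5-(benzyloxy)-2-methylpent-1-en-1-yl]lithium | [Li]/C=C(/C)CCCOCc1ccccc1 | intermediate
8 | (Z)-6-(benzyloxy)-3-methylhex-2-enal | O=C/C=C(/C)CCCOCc1ccccc1 | intermediate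
9 | (S)-4-benzyl-1,3-oxazolidin-2-one | O=C1OC[C@H](Cc2ccccc2)N1 | starting material
10 | pent-4-enoyl chloride | C=CCCC(=O)Cl | starting material
11 | N-lithio derivative of 9 | O=C1OC[C@H](Cc2ccccc2)N1[Li] | intermediate
12 | (S)-4-benzyl-3-(pent-4-enoyl)-1,3-oxazolidin-2-one | O=C1OC[C@H](Cc2ccccc2)N1C(=O)CCC=C | intermediate
13 | dibutylboron (Z)-enolate of 12 | CCCCB(CCCC)O/C(=C\CC=C)N1[C@@H](Cc2ccccc2)COC1=O | intermediate
14 | dibutylboron aldolate of 15 (boron on the C8 oxygen) | O=C1OC[C@H](Cc2ccccc2)N1C(=O)[C@@H](CC=C)[C@H](OB(CCCC)CCCC)/C=C(/C)CCCOCc1ccccc1 | intermediate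
15 | (4S)-4-benzyl-3-[(2S,3R,4Z)-8-(benzyloxy)-3-hydroxy-5-methyl-2-(prop-2-en-1-yl)oct-4-enoyl]-1,3-oxazolidin-2-one | O=C1OC[C@H](Cc2ccccc2)N1C(=O)[C@@H](CC=C)[C@H](O)/C=C(/C)CCCOCc1ccccc1 | intermediate
16 | methyl (2S,3R,4Z)-8-(benzyloxy)-3-hydroxy-5-methyl-2-(prop-2-en-1-yl)oct-4-enoate | COC(=O)[C@@H](CC=C)[C@H](O)/C=C(/C)CCCOCc1ccccc1 | intermediate
17 | (3S,4R,5Z)-9-(benzyloxy)-2,6-dimethyl-3-(prop-2-en-1-yl)non-5-ene-2,4-diol | CC(C)(O)[C@@H](CC=C)[C@H](O)/C=C(/C)CCCOCc1ccccc1 | intermediate
18 | (3S,4R,5Z)-9-(benzyloxy)-2,6-dimethyl-3-(prop-2-en-1-yl)-4-(trimethylsilyloxy)non-5-en-2-ol | CC(C)(O)[C@@H](CC=C)[C@H](O[Si](C)(C)C)/C=C(/C)CCCOCc1ccccc1 | intermediate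
19 | (3S,4R,5Z)-9-(benzyloxy)-2,6-dimethyl-3-(prop-2-en-1-yl)-2-(triethylsilyloxy)-4-(trimethylsilyloxy)non-5-ene | CC[Si](CC)(CC)OC(C)(C)[C@@H](CC=C)[C@H](O[Si](C)(C)C)/C=C(/C)CCCOCc1ccccc1 | intermediate
20 | 9-[(4S,5R,6Z)-10-(benzyloxy)-7-methyl-4-[2-(triethylsilyloxy)propan-2-yl]-5-(trimethylsilyloxy)dec-6-en-1-yl]-9-borabicyclo[3.3.1]nonane | CC[Si](CC)(CC)OC(C)(C)[C@@H](CCCB1C2CCCC1CCC2)[C@H](O[Si](C)(C)C)/C=C(/C)CCCOCc1ccccc1 | intermediate
21 | (4S,5R,6Z)-10-(benzyloxy)-7-methyl-4-[2-(triethylsilyloxy)propan-2-yl]-5-(trimethylsilyloxy)dec-6-en-1-ol | CC[Si](CC)(CC)OC(C)(C)[C@@H](CCCO)[C@H](O[Si](C)(C)C)/C=C(/C)CCCOCc1ccccc1 | intermediate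
22 | (4S,5R,6Z)-10-(benzyloxy)-7-methyl-4-[2-(triethylsilyloxy)propan-2-yl]dec-6-ene-1,5-diol | CC[Si](CC)(CC)OC(C)(C)[C@@H](CCCO)[C@H](O)/C=C(/C)CCCOCc1ccccc1 | intermediate
23 | (5S,6R)-6-[(1Z)-5-(benzyloxy)-2-methylpent-1-en-1-yl]-5-[2-(triethylsilyloxy)propan-2-yl]oxan-2-one | O=C1CC[C@H](C(C)(C)O[Si](CC)(CC)CC)[C@H](O1)/C=C(/C)CCCOCc1ccccc1 | intermediate
24 | (2R,3S)-2-[(1Z)-5-(benzyloxy)-2-methylpent-1-en-1-yl]-3-[2-(triethylsilyloxy)propan-2-yl]-6-(trimethylsilyloxy)-3,4-dihydro-2H-pyran | C[Si](C)(C)OC1=CC[C@H](C(C)(C)O[Si](CC)(CC)CC)[C@H](O1)/C=C(/C)CCCOCc1ccccc1 | intermediate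
25 | trimethylsilyl ester of 26 | c1ccccc1COCCC[C@]2(C)C=C[C@@H](C(C)(C)O[Si](CC)(CC)CC)C[C@H]2C(=O)O[Si](C)(C)C | intermediate
26 | (1R,2R,5S)-2-[3-(benzyloxy)propyl]-2-methyl-5-[2-(triethylsilyloxy)propan-2-yl]cyclohex-3-ene-1-carboxylic acid | c1ccccc1COCCC[C@]2(C)C=C[C@@H](C(C)(C)O[Si](CC)(CC)CC)C[C@H]2C(=O)O | intermediate
27 | acid chloride of 26 | c1ccccc1COCCC[C@]2(C)C=C[C@@H](C(C)(C)O[Si](CC)(CC)CC)C[C@H]2C(=O)Cl | intermediate
28 | (1R,2R,5S)-2-[3-(benzyloxy)propyl]-N-methoxy-N,2-dimethyl-5-[2-(triethylsilyloxy)propan-2-yl]cyclohex-3-ene-1-carboxamide | c1ccccc1COCCC[C@]2(C)C=C[C@@H](C(C)(C)O[Si](CC)(CC)CC)C[C@H]2C(=O)N(C)OC | intermediate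
29 | (1R,2S,5R)-2-(3-hydroxypropyl)-N-methoxy-N,2-dimethyl-5-[2-(triethylsilyloxy)propan-2-yl]cyclohexane-1-carboxamide | OCCC[C@]1(C)CC[C@@H](C(C)(C)O[Si](CC)(CC)CC)C[C@H]1C(=O)N(C)OC | intermediate
30 | (1R,2S,5R)-2-(3-iodopropyl)-N-methoxy-N,2-dimethyl-5-[2-(triethylsilyloxy)propan-2-yl]cyclohexane-1-carboxamide | [I]CCC[C@]1(C)CC[C@@H](C(C)(C)O[Si](CC)(CC)CC)C[C@H]1C(=O)N(C)OC | intermediate
31 | 3-lithiopropyl analogue of 30 | [Li]CCC[C@]1(C)CC[C@@H](C(C)(C)O[Si](CC)(CC)CC)C[C@H]1C(=O)N(C)OC | intermediate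
32 | (4aR,7R,8aR)-4a-methyl-7-[2-(triethylsilyloxy)propan-2-yl]octahydronaphthalen-1(2H)-one | O=C1CCC[C@]2(C)CC[C@@H](C(C)(C)O[Si](CC)(CC)CC)C[C@H]21 | intermediate
33 | triethyl({2-[(2R,4aR,8aS)-4a-methyl-8-methylidenedecahydronaphthalen-2-yl]propan-2-yl}oxy)silane | C=C1CCC[C@]2(C)CC[C@@H](C(C)(C)O[Si](CC)(CC)CC)C[C@H]21 | intermediate
34 | magnolol, 5,5'-di(prop-2-en-1-yl)biphenyl-2,2'-diol | C=CCc1ccc(O)c(-c2cc(CC=C)ccc2O)c1 | starting material
35 | 2'-{[(1R,4aR,7R,8aR)-1,4a-dimethyl-7-[2-(triethylsilyloxy)propan-2-yl]decahydronaphthalen-1-yl]oxy}-5,5'-di(prop-2-en-1-yl)biphenyl-2-ol | C=CCc1ccc(O)c(-c2cc(CC=C)ccc2O[C@]2(C)CCC[C@]3(C)CC[C@@H](C(C)(C)O[Si](CC)(CC)CC)C[C@H]32)c1 | intermediate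
36 | eudesmagnolol, 2'-{[(1R,4aR,7R,8aR)-7-(2-hydroxypropan-2-yl)-1,4a-dimethyldecahydronaphthalen-1-yl]oxy}-5,5'-di(prop-2-en-1-yl)biphenyl-2-ol | C=CCc1ccc(O)c(-c2cc(CC=C)ccc2O[C@]2(C)CCC[C@]3(C)CC[C@@H](C(C)(C)O)C[C@H]32)c1 | target

Total step count: 17.
Longest linear sequence: 16 steps (steps 1, 2 and 4 to 17, from benzyl 3-bromopropyl ether 1).

Steps most likely to fail

1. Etherification, step 16. Proton loss from the C4 cation may outrun capture by the phenol, so that the double bond migrates into ring A or to C4=C5 (with possible erosion at C5). Longer exposure to acid may also bring C-alkylation of the phenol or loss of the silyl ether. The fallback generates the same cation from a leaving group under milder conditions. From 33, epoxidation on the less hindered α face (mCPBA, NaHCO3, CH2Cl2) should give the 4α,15-epoxide F1. Hydride opening at the CH2 terminus (LiEt3BH, THF) then gives the tertiary 4α-alcohol F2, and Cl3CCN with catalytic KH gives the trichloroacetimidate F3. F3 should alkylate magnolol 34 under catalytic BF3·OEt2 at −30 °C, in the way tert-butyl trichloroacetimidate gives aryl tert-butyl ethers, which returns to the route at 35.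

2. Ring contraction, step 10. Incomplete O-silylation, ketene formation from the lactone enolate, or ionisation of the allylic C8–O bond during heating would lead to elimination and to leakage of the stereochemical relay. The fallback keeps the [3,3] disconnection but moves it to the enol-ether oxidation level, which needs no enolate. From 23, DIBAL-H (CH2Cl2, −78 °C) gives the lactol F4, and dehydration (MsCl, Et3N, then warming) gives the 3,4-dihydro-2H-pyran F5. Its thermal Claisen rearrangement (o-xylene, sealed tube, about 190 °C) passes through the same boat and should give the cyclohexenecarbaldehyde F6 with the same configuration at C5 and C10. Chlorite oxidation (NaClO2, NaH2PO4, 2-methylbut-2-ene, t-BuOH/H2O) returns to the route at 26.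

3. Ring A closure, step 14. Attack of t-BuLi on the amide, deprotonation at C5 or at the N-methoxy group, or protonation of the alkyllithium before it cyclises would lower the conversion. The fallback replaces the organolithium acylation by a reductive Barbier cyclisation onto an aldehyde. From 30, DIBAL-H (THF, −78 °C) reduces the Weinreb amide to the iodo aldehyde F7. SmI2 in THF/HMPA should close ring A to the secondary alcohol F8 (both C4 epimers), and Dess–Martin periodinane returns to the route at 32.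

Further compounds
F1 | step 16 | triethyl({2-[(1R,4aR,7R,8aR)-4a-methyloctahydro-2H-spiro[naphthalene-1,2'-oxiran]-7-yl]propan-2-yl}oxy)silane (4α,15-epoxide, oxygen on the α face) | O1C[C@]12CCC[C@]3(C)CC[C@@H](C(C)(C)O[Si](CC)(CC)CC)C[C@H]32
F2 | step 16 | (1R,4aR,7R,8aR)-1,4a-dimethyl-7-[2-(triethylsilyloxy)propan-2-yl]decahydronaphthalen-1-ol | O[C@]1(C)CCC[C@]2(C)CC[C@@H](C(C)(C)O[Si](CC)(CC)CC)C[C@H]21
F3 | step 16 | (1R,4aR,7R,8aR)-1,4a-dimethyl-7-[2-(triethylsilyloxy)propan-2-yl]decahydronaphthalen-1-yl 2,2,2-trichloroethanimidate | ClC(Cl)(Cl)C(=N)O[C@]1(C)CCC[C@]2(C)CC[C@@H](C(C)(C)O[Si](CC)(CC)CC)C[C@H]21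
F4 | step 10 | (5S,6R)-6-[(1Z)-5-(benzyloxy)-2-methylpent-1-en-1-yl]-5-[2-(triethylsilyloxy)propan-2-yl]oxan-2-ol (both anomers) | OC1CC[C@H](C(C)(C)O[Si](CC)(CC)CC)[C@H](O1)/C=C(/C)CCCOCc1ccccc1
F5 | step 10 | (2R,3S)-2-[(1Z)-5-(benzyloxy)-2-methylpent-1-en-1-yl]-3-[2-(triethylsilyloxy)propan-2-yl]-3,4-dihydro-2H-pyran | C1=CC[C@H](C(C)(C)O[Si](CC)(CC)CC)[C@H](O1)/C=C(/C)CCCOCc1ccccc1
F6 | step 10 | (1R,2R,5S)-2-[3-(benzyloxy)propyl]-2-methyl-5-[2-(triethylsilyloxy)propan-2-yl]cyclohex-3-ene-1-carbaldehyde | c1ccccc1COCCC[C@]2(C)C=C[C@@H](C(C)(C)O[Si](CC)(CC)CC)C[C@H]2C=O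
F7 | step 14 | (1R,2S,5R)-2-(3-iodopropyl)-2-methyl-5-[2-(triethylsilyloxy)propan-2-yl]cyclohexane-1-carbaldehyde | [I]CCC[C@]1(C)CC[C@@H](C(C)(C)O[Si](CC)(CC)CC)C[C@H]1C=O
F8 | step 14 | (4aR,7R,8aR)-4a-methyl-7-[2-(triethylsilyloxy)propan-2-yl]decahydronaphthalen-1-ol (both C1 epimers) | OC1CCC[C@]2(C)CC[C@@H](C(C)(C)O[Si](CC)(CC)CC)C[C@H]21
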